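**Plan**

1. Retrosynthesis: (a) cut the aryl ether O–C-8 of the pyranone (chroman-4-one) ring, i.e. an oxidative para C–O coupling of a ring-A phenol; (b) move the benzylic ether O-7–CH(aryl) of the dihydrofuran back to the aroyl-ring oxygen, which gives a temporary 3-aryl-3-hydroxychroman-4-one; (c) cut its C-3–C-4 bond (crossed benzoin); (d) cut the aryl–acyl bond at C-8 of the flavan.
2. Forward: (−)-epiafzelechin (rings A, C, B) → benzylation and C-8 bromination → C-8 acylation with an α-aryloxy ester → temporary chromanone ring by NHC benzoin → debenzylation → quinone-methide ring switch to the 7-O,8-C-fused dihydrofuran → pyranone ring closed last by dearomatising ring A.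
3. Stereochemistry: C-2/C-3 of the flavan come from the chiral pool; the tertiary carbinol from the chiral triazolium catalyst (step 8); the CH(aryl) centre from thermodynamic control in the ring switch (aryl trans to aroyl, step 10); the quaternary C-8 from the carbinol through the aroyl tether (cis ring fusion, step 11).
4. Enabling feature: ring A is a phloroglucinol ring whose free 5-OH is para to C-8. C-8 carries the carbinol carbon, and the ortho-OH of the 2,4,6-trihydroxybenzoyl group on that carbon lies five atoms from C-8, so two-electron oxidation of ring A is trapped as a six-membered aryl ether. The carbinol carbon has no hydrogen and cannot give a quinone methide.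

Key step: step 11

Assumption: (−)-epiafzelechin and methyl (±)-4-hydroxymandelate are bought; the triazolium enantiomer named in step 8 is assumed to give the 3S carbinol, and its antipode would be used if the opposite sense were found.

Step 1
Reactants: 1 (−)-epiafzelechin
Product: 2 5,7,4'-tri-O-benzyl-epiafzelechin
Conditions: BnBr (3.1 equiv), K2CO3, DMF, 0 °C to rt
Reagents that add atoms: benzyl bromide BrCc1ccccc1
Why: Williamson etherification of the three phenols under K2CO3 should leave the less acidic secondary 3-OH free and touches no stereocentre, the 2R,3R centres coming from the chiral pool.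

Step 2
Reactants: 2 5,7,4'-tri-O-benzyl-epiafzelechin
Product: 3 8-bromo-5,7,4'-tri-O-benzyl-epiafzelechin
Conditions: NBS (1.0 equiv), CH2Cl2, −78 to −40 °C
Reagents that add atoms: N-bromosuccinimide O=C1CCC(=O)N1Br
Why: Electrophilic aromatic bromination of ring A should go to C-8, the usual site of attack in 5,7-di-O-benzyl flavan-3-ols, because C-6 is flanked by two benzyloxy groups.

Step 3
Reactants: 4 2,4,6-trihydroxybenzaldehyde
Product: 5 2-hydroxy-4,6-bis(benzyloxy)benzaldehyde
Conditions: BnBr (2.05 equiv), K2CO3, DMF, 0 °C to rt
Reagents that add atoms: benzyl bromide BrCc1ccccc1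
Why: Williamson benzylation should take the 4-OH and one ortho-OH, while the second ortho-OH is hydrogen-bonded to the aldehyde and is kept for the later ether link.

Step 4
Reactants: 6 methyl (±)-4-hydroxymandelate
Product: 7 methyl (±)-2-[4-(benzyloxy)phenyl]-2-hydroxyacetate
Conditions: BnBr (1.05 equiv), K2CO3, acetone, reflux
Reagents that add atoms: benzyl bromide BrCc1ccccc1
Why: Chemoselective Williamson benzylation of the phenol, since K2CO3 does not deprotonate the secondary alcohol.

Step 5
Reactants: 7 methyl (±)-2-[4-(benzyloxy)phenyl]-2-hydroxyacetate; 5 2-hydroxy-4,6-bis(benzyloxy)benzaldehyde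
Product: 8 methyl (±)-2-[4-(benzyloxy)phenyl]-2-[3,5-bis(benzyloxy)-2-formylphenoxy]acetate
Conditions: PPh3, DIAD, THF, 0 °C to rt
Reagents that add atoms: none
Why: Mitsunobu etherification in which the acidic ortho-formyl phenol displaces the activated benzylic hydroxyl with inversion, which is irrelevant because 7 is racemic and this centre is re-set in step 10.

Step 6
Reactants: 8 methyl (±)-2-[4-(benzyloxy)phenyl]-2-[3,5-bis(benzyloxy)-2-formylphenoxy]acetate
Product: 9 methyl (±)-2-[4-(benzyloxy)phenyl]-2-[3,5-bis(benzyloxy)-2-(dimethoxymethyl)phenoxy]acetate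
Conditions: HC(OMe)3, p-TsOH·H2O (cat.), MeOH, rt
Reagents that add atoms: trimethyl orthoformate COC(OC)OC
Why: Acid-catalysed acetalisation masks the aldehyde against the aryllithium of step 7, and an electron-rich benzaldehyde acetal is released again by dilute acid.

Step 7
Reactants: 3 8-bromo-5,7,4'-tri-O-benzyl-epiafzelechin; 9 methyl (±)-2-[4-(benzyloxy)phenyl]-2-[3,5-bis(benzyloxy)-2-(dimethoxymethyl)phenoxy]acetate
Product: 12 8-[2-aryl-2-(aryloxy)acetyl]flavan keto aldehyde, via dilithiated flavan 10 (not isolated), via ketone dimethyl acetal 11 (not isolated)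
Conditions: n-BuLi (2.1 equiv), THF, −78 °C; then 9, CeCl3 (additive), −78 to −40 °C; then 1 M HCl (aq), THF, 0 °C
Reagents that add atoms: water O
Why: Bromine–lithium exchange at C-8 (the first equivalent of n-BuLi takes the 3-OH proton) followed by acyl substitution on the methyl ester should stop at the doubly ortho-substituted aryl ketone, because the tetrahedral intermediate is chelated by the α-aryloxy oxygen and CeCl3 curbs enolisation; aqueous acid then hydrolyses the acetal, and the aryloxy-bearing carbon stays an epimer mixture.

Step 8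
Reactants: 12 8-[2-aryl-2-(aryloxy)acetyl]flavan keto aldehyde
Product: 13 (3S)-3-(flavan-8-yl)-3-hydroxychroman-4-one with six benzyl ethers (temporary ring)
Conditions: (5aS,10bR)-2-(pentafluorophenyl)-5a,10b-dihydro-4H,6H-indeno[2,1-b][1,2,4]triazolo[4,3-d][1,4]oxazin-2-ium tetrafluoroborate (15 mol %), i-Pr2NEt (15 mol %), toluene, rt
Reagents that add atoms: none
Why: Enantioselective NHC-catalysed intramolecular crossed benzoin reaction, the established route to 3-hydroxychroman-4-ones, in which the Breslow intermediate of the aldehyde adds to the ketone in a six-membered closure; the chiral triazolylidene chooses the ketone face and should fix the tertiary carbinol as 3S, while the base-labile aryloxy centre lets both epimers of 12 converge.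

Step 9
Reactants: 13 (3S)-3-(flavan-8-yl)-3-hydroxychroman-4-one with six benzyl ethers
Product: 14 (3S)-3,5,7-trihydroxy-2-(4-hydroxyphenyl)-3-(epiafzelechin-8-yl)chroman-4-one
Conditions: H2 (1 atm), Pd(OH)2 on carbon, THF/MeOH, rt
Reagents that add atoms: none
Why: Hydrogenolysis of the six benzyl aryl ethers under neutral conditions, where the cyclic benzylic ethers of the flavan and chromanone rings, the aryl ketone and the tertiary carbinol should react far more slowly and no stereocentre is touched.

Step 10
Reactants: 14 (3S)-3,5,7-trihydroxy-2-(4-hydroxyphenyl)-3-(epiafzelechin-8-yl)chroman-4-one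
Product: 16 dihydrobenzofuranol (ring-A 5-OH free), via quinone methide 15 (not isolated)
Conditions: NaHCO3 (0.2 equiv), degassed MeOH/H2O, 45 °C
Reagents that add atoms: none
Why: Proposed new method: near pH 8 the 4-hydroxyphenyl group at C-2 of the temporary chromanone ring is partly deprotonated and expels the acyl-stabilised ring phenoxide by 1,6-elimination to give p-quinone methide 15, which can re-close either with the released phenol (back to 14) or with the 7-OH of ring A (five-membered ring); both closures are reversible, so the mixture should drain to 16, where the ether is held by the less acidic phenol and the hydroxy ketone is chelated, with the aryl group settling trans to the aroyl group (cis to OH) under thermodynamic control and the carbinol untouched; the closest known reaction type is the base-induced ring opening and reclosure of 4'-hydroxyflavanones and dihydroflavonols through quinone methides (C-2 epimerisation), together with phenol addition to p-quinone methides giving 2-aryl-2,3-dihydrobenzofurans.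

Step 11
Reactants: 16 dihydrobenzofuranol (ring-A 5-OH free)
Product: 17 target CNP0170480.3
Conditions: PhI(OAc)2 (1.05 equiv), (CF3)2CHOH/MeCN, −40 °C
Reagents that add atoms: none
Why: PhI(OAc)2 exchanges acetate for the phenols reversibly, and the aryloxy-λ3-iodane of the ring-A 5-OH collapses with loss of PhI to a phenoxenium-type cation whose para carbon C-8 is captured by the ortho-OH of the 2,4,6-trihydroxybenzoyl group (two-electron oxidative dearomatisation, loss of 2 H). The closest known reaction type is the oxidative dearomatising para C–O phenol coupling that turns o-hydroxybenzophenones into grisan spirodienones and p-alkylphenols into p-quinol ethers with hypervalent iodine. The pyranone ring closes in a 6-exo-trig mode (O onto C-8, whose π bonds lie outside the new ring), and the cross-conjugated dienone with its two vinylogous ester oxygens (O-7 and O-1) forms at the same time. The only new stereocentre, the quaternary C-8, is set by the neighbouring carbinol carbon: the aroyl tether reaches C-8 only from the face it occupies, so the dihydrofuran and pyranone rings are cis-fused with O–C-8 anti to the tertiary OH. The step needs chemoselective oxidation of ring A among six phenols and attack at C-8 rather than at an ortho carbon: ring A is the only non-acylated phloroglucinol ring, ligand exchange is reversible so the pathway with the intramolecular six-membered capture should win, C-6 and C-4a cannot be reached by the tether, and the fully substituted carbinol carbon excludes quinone-methide formation. One equivalent of oxidant at −40 °C and a neutral work-up are used because the product could undergo retro-aldol cleavage in base.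

**Compound list**

1 | (−)-epiafzelechin, (2R,3R)-2-(4-hydroxyphenyl)chromane-3,5,7-triol | Oc1cc(O)c2C[C@@H](O)[C@@H](c3ccc(O)cc3)Oc2c1 | starting material
2 | 5,7,4'-tri-O-benzyl-epiafzelechin, (2R,3R), 3-OH free | c1ccccc1COc1cc(OCc2ccccc2)c2C[C@@H](O)[C@@H](c3ccc(OCc4ccccc4)cc3)Oc2c1 | intermediate
3 | 8-bromo-5,7,4'-tri-O-benzyl-epiafzelechin | c1ccccc1COc1cc(OCc2ccccc2)c2C[C@@H](O)[C@@H](c3ccc(OCc4ccccc4)cc3)Oc2c1Br | intermediate
4 | 2,4,6-trihydroxybenzaldehyde | O=Cc1c(O)cc(O)cc1O | starting material
5 | 2-hydroxy-4,6-bis(benzyloxy)benzaldehyde | O=Cc1c(O)cc(OCc2ccccc2)cc1OCc1ccccc1 | intermediate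
6 | methyl (±)-4-hydroxymandelate | COC(=O)C(O)c1ccc(O)cc1 | starting material
7 | methyl (±)-2-[4-(benzyloxy)phenyl]-2-hydroxyacetate | COC(=O)C(O)c1ccc(OCc2ccccc2)cc1 | intermediate
8 | methyl (±)-2-[4-(benzyloxy)phenyl]-2-[3,5-bis(benzyloxy)-2-formylphenoxy]acetate | COC(=O)C(Oc1cc(OCc2ccccc2)cc(OCc2ccccc2)c1C=O)c1ccc(OCc2ccccc2)cc1 | intermediate
9 | methyl (±)-2-[4-(benzyloxy)phenyl]-2-[3,5-bis(benzyloxy)-2-(dimethoxymethyl)phenoxy]acetate | COC(=O)C(Oc1cc(OCc2ccccc2)cc(OCc2ccccc2)c1C(OC)OC)c1ccc(OCc2ccccc2)cc1 | intermediate
10 | dilithiated flavan (8-lithio, 3-O-lithium alkoxide of 3) | c1ccccc1COc1cc(OCc2ccccc2)c2C[C@@H](O[Li])[C@@H](c3ccc(OCc4ccccc4)cc3)Oc2c1[Li] | intermediate (not isolated)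
11 | ketone dimethyl acetal (8-acylated flavan, aldehyde still masked; both epimers at the aryloxy carbon) | c1ccccc1COc1cc(OCc2ccccc2)c2C[C@@H](O)[C@@H](c3ccc(OCc4ccccc4)cc3)Oc2c1C(=O)C(Oc1cc(OCc2ccccc2)cc(OCc2ccccc2)c1C(OC)OC)c1ccc(OCc2ccccc2)cc1 | intermediate (not isolated)
12 | keto aldehyde: 8-{2-[4-(benzyloxy)phenyl]-2-[3,5-bis(benzyloxy)-2-formylphenoxy]acetyl}-5,7,4'-tri-O-benzyl-epiafzelechin (both epimers at the aryloxy carbon) | c1ccccc1COc1cc(OCc2ccccc2)c2C[C@@H](O)[C@@H](c3ccc(OCc4ccccc4)cc3)Oc2c1C(=O)C(Oc1cc(OCc2ccccc2)cc(OCc2ccccc2)c1C=O)c1ccc(OCc2ccccc2)cc1 | intermediate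
13 | (3S)-5,7-bis(benzyloxy)-2-[4-(benzyloxy)phenyl]-3-hydroxy-3-(5,7,4'-tri-O-benzyl-epiafzelechin-8-yl)chroman-4-one (temporary ring; C-2 not controlled, re-set in step 10) | c1ccccc1COc1cc(OCc2ccccc2)c(c2c1C[C@@H](O)[C@@H](c1ccc(OCc3ccccc3)cc1)O2)[C@@]1(O)C(=O)c2c(OCc3ccccc3)cc(OCc3ccccc3)cc2OC1c1ccc(OCc2ccccc2)cc1 | intermediate
14 | (3S)-3,5,7-trihydroxy-2-(4-hydroxyphenyl)-3-[(2R,3R)-3,5,7-trihydroxy-2-(4-hydroxyphenyl)chroman-8-yl]chroman-4-one (C-2 not controlled) | Oc1cc(O)c(c2c1C[C@@H](O)[C@@H](c1ccc(O)cc1)O2)[C@@]1(O)C(=O)c2c(O)cc(O)cc2OC1c1ccc(O)cc1 | intermediate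
15 | ring-opened p-quinone methide (carbinol carbon bearing the epiafzelechin-8-yl group, the 2,4,6-trihydroxybenzoyl group and the quinone-methide CH) | Oc1cc(O)c(c2c1C[C@@H](O)[C@@H](c1ccc(O)cc1)O2)[C@@](O)(C(=O)c1c(O)cc(O)cc1O)C=C1C=CC(=O)C=C1 | intermediate (not isolated)
16 | dihydrobenzofuranol: (2S,3S)-3-hydroxy-2-(4-hydroxyphenyl)-3-(2,4,6-trihydroxybenzoyl)-2,3-dihydrofuran fused through O-7 and C-8 to (2R,3R)-epiafzelechin; aryl cis to the 3-OH, ring-A 5-OH free | Oc1cc2O[C@@H](c3ccc(O)cc3)[C@](O)(C(=O)c4c(O)cc(O)cc4O)c2c3c1C[C@@H](O)[C@@H](c1ccc(O)cc1)O3 | intermediate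
17 | target CNP0170480.3 (cis-fused dihydrofuran/pyranone on the dearomatised ring-A dienone) | O=C1C=C2O[C@@H](c3ccc(O)cc3)[C@]3(O)C(=O)c4c(O)cc(O)cc4O[C@]23C2=C1C[C@@H](O)[C@@H](c1ccc(O)cc1)O2 | target

**Step count and risks**

Total step count: 11. Longest linear sequence: 8 steps (steps 4, 5, 6, 7, 8, 9, 10, 11 from 6; the branch from 4 through steps 3 and 5–11 is equally long; the flavan branch has 7).

Step 10 (bears the label) is the riskiest. The quinone-methide equilibrium may not drain to the five-membered ether, since re-closure by the chelated aroyl-ring phenol may remain preferred. The free heptaphenol may also be lost to air oxidation or a base-induced α-ketol shift while it equilibrates. The fallback uses known chemistry, sets out from 13 and comes back at 16; it is a kinetic, Lewis-acid-driven ring switch on the benzylated stage. BCl3 (CH2Cl2, −78 °C) chelates between the 4-carbonyl and O-1 of the temporary chromanone ring, which is the established chelation-controlled cleavage of ethers ortho to an aryl ketone, and ionises the p-benzyloxybenzylic C-2–O-1 bond. The neighbouring 7-benzyloxy oxygen captures the cation and loses benzyl chloride (debenzylative cycloetherification), and the same chelation removes the ortho benzyl ether of the aroyl ring. This should give the tetra-O-benzyl dihydrobenzofuranol F1. Hydrogenolysis (H2, Pd(OH)2 on carbon) then gives 16; if the aryl-bearing centre is not yet trans to the aroyl group it would equilibrate under the buffer of step 10.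

Step 8 is next. Addition of the Breslow intermediate to the doubly ortho-substituted aryl ketone may be slow. Base-induced intramolecular aldol attack of the enolisable α-aryloxy ketone on the aldehyde (Rap–Stoermer-type) or poor facial selection could then take over. The fallback sets out from 12 and comes back at 13; it replaces umpolung by reductive carbonyl coupling. SmI2 (THF/t-BuOH, −78 °C) should effect an intramolecular ketone–aldehyde pinacol cyclisation to the chromane-3,4-diol F2 (new centres not controlled). MnO2 (CH2Cl2) then oxidises the secondary benzylic alcohol to the 4-ketone 13. The carbinol configuration is then not reagent-controlled, and the 3S epimer, a diastereomer because of the flavan, would have to be separated by chromatography.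

Step 11 is third. The two 4-hydroxyphenyl rings may be oxidised competitively (phenoxenium formation, then quinone-methide cleavage of the benzylic C–O bonds), or the product may be over-oxidised. The fallback sets out from 16 and comes back at 17; it masks the unhindered phenols first. TBSCl (3 equiv), imidazole, DMF, −20 °C should silylate the two 4-hydroxyphenyl groups and the 4-OH of the aroyl ring, while the ortho-substituted ring-A 5-OH and the chelated 2- and 6-OH stay free, giving the tris-silyl ether F3. The same PhI(OAc)2 oxidation gives the silylated dienone F4, and HF·pyridine (THF, 0 °C) removes the three silyl groups to give 17.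

**Further compounds**

F1 | step 10 | tetra-O-benzyl ether of 16 (benzyl on ring-A 5-O, on both 4-hydroxyphenyl oxygens and on the 4-O of the aroyl ring) | c1ccccc1COc1cc2O[C@@H](c3ccc(OCc4ccccc4)cc3)[C@](O)(C(=O)c4c(O)cc(OCc5ccccc5)cc4O)c2c3c1C[C@@H](O)[C@@H](c1ccc(OCc2ccccc2)cc1)O3
F2 | step 8 | 5,7-bis(benzyloxy)-2-[4-(benzyloxy)phenyl]-3-(5,7,4'-tri-O-benzyl-epiafzelechin-8-yl)chromane-3,4-diol (new centres not controlled) | c1ccccc1COc1cc(OCc2ccccc2)c(c2c1C[C@@H](O)[C@@H](c1ccc(OCc3ccccc3)cc1)O2)C1(O)C(O)c2c(OCc3ccccc3)cc(OCc3ccccc3)cc2OC1c1ccc(OCc2ccccc2)cc1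
F3 | step 11 | tris-O-TBS ether of 16 (silyl on both 4-hydroxyphenyl oxygens and on the 4-O of the aroyl ring) | Oc1cc2O[C@@H](c3ccc(O[Si](C)(C)C(C)(C)C)cc3)[C@](O)(C(=O)c4c(O)cc(O[Si](C)(C)C(C)(C)C)cc4O)c2c3c1C[C@@H](O)[C@@H](c1ccc(O[Si](C)(C)C(C)(C)C)cc1)O3
F4 | step 11 | tris-O-TBS ether of 17 | O=C1C=C2O[C@@H](c3ccc(O[Si](C)(C)C(C)(C)C)cc3)[C@]3(O)C(=O)c4c(O)cc(O[Si](C)(C)C(C)(C)C)cc4O[C@]23C2=C1C[C@@H](O)[C@@H](c1ccc(O[Si](C)(C)C(C)(C)C)cc1)O2
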